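Compound numbering used throughout: **1** 1,2,3,4-tetramethoxybenzene, **2** acetic anhydride, **3** the aryl methyl ketone, **4** methyl 4-methoxybenzoate, **5** the 1,3-diketone, **6** its 2-acetate, **7** the 3-acetoxyflavone, **8** the target.

## Analysis of the target

The target is a flavonol: a benzo ring A fused through C4a and C8a to a 4-pyranone ring C (O1, C2, C3, C4), with a 4-methoxyphenyl ring B on C2 and a free enolic hydroxyl on C3. Ring A is hexasubstituted, with methoxyls on C5, C6, C7 and C8, so that O1 and the four methoxyls form an unbroken row of five oxygens around it. There is no stereocenter, so the difficulty is purely regiochemical: building this crowded, very electron-rich ring next to the pyranone. The sensitive points are the 3-hydroxy-4-pyranone (acidic, chelating, cleaved by oxygen as its anion), the C5 methoxyl peri to the C4 carbonyl (lost to strong Lewis acids through chelation), and ring A itself, whose para-related C5 and C8 methoxyls invite oxidation to a quinone. The classical closures of ring C through the C2–O1 bond need a ring A phenol that already carries five oxygens, which is not a convenient starting material. The strategy rests on the O1–C8a bond. If it is cut, C8a becomes the single C–H carbon of a 2,3,4,5-tetramethoxyphenyl ketone, ortho to the C8 methoxyl and para to the C6 methoxyl, and that ring is one acylation away from a symmetrical tetramethoxybenzene. The oxygen that becomes O1 is then already present as a carbonyl or enol oxygen of a 1,3-diketone, placed so that its closure on that carbon makes a six-membered ring.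

## Retrosynthetic reasoning

Target **8** is first taken back to its 3-acetate **7**; only the acetyl C–O bond is cut. The acetate is the form in which the C3 oxygen is introduced, and it keeps C3 from being a free enol or α-hydroxy ketone during the oxidative ring closure. The forward step only has to exchange an enol ester under mild base without disturbing five aryl methyl ethers.

In **7** the O1–C8a bond is cut, which opens ring C and gives the acyclic 2-acetoxy-1,3-diketone **6** (racemic at the central carbon, which returns to sp2 C3 on closure). The cut is made here and not at C2–O1, because a C2–O1 cut leaves the oxygen on ring A, which would then need five oxygens before the pyranone is made. Cutting O1–C8a leaves the oxygen on the diketone and asks ring A for only four methoxyls and one C–H. The forward reaction must remove two hydrogens, the C8a–H and the enol O–H, and join oxygen to carbon. An anodic oxidation is chosen because the tetramethoxyphenyl ring is the most easily oxidized part of **6** and its only C–H is the carbon wanted.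

Diketone **6** is simplified to diketone **5** by cutting the C3–O bond. The central carbon of **5** is the only doubly activated position, so an electrophilic oxygen transfer from a hypervalent iodine diacetate should find it unaided, and the acetoxy group arrives in the form needed for the key step.

Diketone **5** is cut between its central carbon and the 4-methoxybenzoyl carbonyl (the future C2–C3 bond), giving methyl ketone **3** and ester **4**. This pairing is preferred to the reverse one (cutting the future C3–C4 bond) because **4** is purchasable and has no α-hydrogen, whereas the reverse pairing needs a tetramethoxybenzoate ester that would itself have to be made. The forward reaction is a crossed Claisen condensation in which only **3** can form an enolate.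

Ketone **3** is cut at the aryl–carbonyl bond (the future C4–C4a bond) to arene **1** and the acetyl donor **2**. The two C–H positions of **1** are equivalent by symmetry, so acylation can give only one ketone, and the remaining C–H of **3** is automatically the carbon that becomes C8a. The forward reaction must acylate without cleaving the methoxyl that ends up ortho to the carbonyl, which argues for a catalytic Lewis acid and the anhydride.

## Alternatives that were turned down

Alternative 1: Ring A is built, not bought. The key step would deliver hydroquinone A1 by cutting C8–C8a (and, one step earlier, C4a–C5). Ring A then comes from dimethyl squarate A3, and rings C and B from a 2-aryl-3-benzyloxy-4-pyranone metallated at the carbon next to its carbonyl. Addition to A3 gives the 4-hydroxycyclobutenone A2. Heating opens the four-membered ring to a dienylketene, which closes by 6π-electrocyclization onto the pyranone C–H carbon and tautomerizes to A1.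
- For: the four oxygens of ring A are placed by the squarate, no substitution on a crowded arene is needed, and this ring-opening/electrocyclization sequence is an established way to fully substituted hydroquinones. On precedent for the key step this alternative is stronger.
- Against: a 4-pyranone is a conjugate acceptor and its metallated form is hard to make and to add cleanly to A3. A1 then needs methylation of both phenols (one chelated to the C4 carbonyl) and removal of the benzyl group, and the pyranone must be made first.
- Comparison: the step count is roughly twice that of the chosen route, which takes all four ring A methoxyls from one purchased arene and uses no protecting group beyond the acetate that also sets the C3 oxidation level.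

Alternative 2: Ring C is formed last by inserting C3 into a benzofuran. The C2–C3 and C3–C4 bonds are cut, leading from the 3-bromochromone A4 back to the 3-silyloxybenzofuran A5 and dibromocarbene A6. In the forward sense A6 adds to the furan double bond of A5, and the dibromocyclopropane opens with loss of bromide and of the silyl group to give A4.
- For: ring expansion of electron-rich five-membered heteroaromatics by dihalocarbenes is a known reaction type, so the key step is less speculative than an anodic C–H etherification, and no question arises of which ring is oxidized.
- Against: the inserted carbon arrives as C–Br, so a further step must turn a hindered vinyl bromide into the C3 hydroxyl. The alkoxide base that generates A6 can also cleave the silyl enol ether, after which the enolate is attacked at carbon without expansion. The double bond is tetrasubstituted and flanked by two aryl groups. The benzofuranone behind A5 already demands a ring A phenol with five oxygens, the very intermediate the chosen route avoids.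
- Comparison: the chosen route has C3 at the correct oxidation level from the acetoxylation onward and reaches the target in five steps.

Alternative 3: Ring B is built on a finished chromone. The C1'–C6' and C2'–C3' bonds are cut, so that the 4'-phenol A7 comes from the 2-ethynylchromone A8 and (E)-1-methoxy-3-(trimethylsilyloxy)buta-1,3-diene A9. The alkyne of A8, conjugated through C2=C3 to the C4 carbonyl, is an electron-poor dienophile. Cycloaddition with the nucleophilic diene terminus at the alkyne CH, followed by loss of the methoxy and silyl groups, gives the para-hydroxyphenyl ring as one regioisomer.
- For: this Diels–Alder/aromatization sequence with acceptor alkynes is reliable and regioselective, more so than the proposed electrolysis.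
- Against: ring B is the one part of the target that can be bought complete, as in ester **4**, yet the plan spends its key step there. The hard part, the hexasubstituted ring A fused to an oxygenated pyranone, must already exist inside A8 and again requires a pentaoxygenated phenol ketone. Afterwards the new phenol must be methylated and the benzyl ether removed.
- Comparison: the chosen route puts its one uncertain step where the structural difficulty lies and takes ring B intact from **4**.

Key step: step 4

Remark: **1** is taken as a purchasable arene, acetic anhydride serves as the acetyl source so that a catalytic Lewis acid suffices, and the silyl group of A5 is taken as tert-butyldimethylsilyl.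

## Route

Step 1
Reactants: 1 1,2,3,4-tetramethoxybenzene; 2 acetic anhydride
Product: 3 1-(2,3,4,5-tetramethoxyphenyl)ethan-1-one
Conditions: Sc(OTf)3 (10 mol %), MeNO2, 50 °C
Reagents that add atoms: none
Why: Friedel–Crafts acylation catalysed by a metal triflate: the two free positions of 1 are equivalent by symmetry and each lies ortho to one methoxyl and para to another, so only one ketone can form, and the acyl group then deactivates the ring against a second acylation. The catalytic Lewis acid with the anhydride is chosen over stoichiometric AlCl3 so that the methoxyl next to the new carbonyl is not cleaved by chelation.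

Step 2
Reactants: 3 1-(2,3,4,5-tetramethoxyphenyl)ethan-1-one; 4 methyl 4-methoxybenzoate
Product: 5 1-(4-methoxyphenyl)-3-(2,3,4,5-tetramethoxyphenyl)propane-1,3-dione
Conditions: NaH (2.5 equiv), THF, reflux; then aq. HCl
Reagents that add atoms: none
Why: Crossed Claisen condensation: only 3 can enolize, 4 has no α-hydrogen and cannot self-condense, and deprotonation of the product 1,3-diketone by the excess base pulls the equilibrium forward. The aryl methyl ethers are inert to NaH in THF, and 5 should be isolated after acidification, mainly as its enol.

Step 3
Reactants: 5 1-(4-methoxyphenyl)-3-(2,3,4,5-tetramethoxyphenyl)propane-1,3-dione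
Product: 6 1-(4-methoxyphenyl)-1,3-dioxo-3-(2,3,4,5-tetramethoxyphenyl)propan-2-yl acetate (racemic)
Conditions: PhI(OAc)2 (1.1 equiv), AcOH, rt
Reagents that add atoms: (diacetoxyiodo)benzene, CC(=O)OI(OC(C)=O)c1ccccc1
Why: α-Acetoxylation of a 1,3-dicarbonyl compound with a hypervalent iodine diacetate: the enol of 5 is captured by the iodine reagent and acetate then displaces iodobenzene from the central carbon. The product is far less enolized than 5, which disfavours a second acetoxylation, and the acyl-substituted methoxyarenes are not oxidized by PhI(OAc)2 in acetic acid. The new stereocenter forms racemic and is of no consequence because it becomes sp2 in step 4.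

Step 4
Reactants: 6 1-(4-methoxyphenyl)-1,3-dioxo-3-(2,3,4,5-tetramethoxyphenyl)propan-2-yl acetate (racemic)
Product: 7 5,6,7,8-tetramethoxy-2-(4-methoxyphenyl)-4-oxo-4H-chromen-3-yl acetate
Conditions: undivided cell, graphite anode, Pt cathode, constant current (about 5 mA cm−2, 2.2 F mol−1), nBu4NPF6 (0.1 M), (CF3)2CHOH/CH2Cl2 1:1, rt, argon, dry
Reagents that add atoms: none
Why: Proposed new method: an intramolecular anodic C–H/O–H coupling that joins the enol (or keto carbonyl) oxygen of a 1,3-diketone to an arene C–H carbon has not been shown; the closest known reaction types are the anodic dehydrogenative lactonization of biaryl-2-carboxylic acids to benzocoumarins and the copper-catalysed intramolecular O-arylation of 2-haloaryl 1,3-diketones to flavones. One-electron oxidation at graphite should occur at the tetramethoxyphenyl ring, which has four donors against one acyl group and is expected to be oxidized well below the 4-methoxybenzoyl ring with its single donor para to a carbonyl. In the radical cation the only C–H carbon lies ortho to one methoxyl and para to another and carries a large share of the hole; the oxygen of the 4-methoxybenzoyl carbonyl, as the enol OH or as the keto oxygen followed by loss of the acidic central proton, adds there in a six-membered closure onto a trigonal ring carbon (6-endo with respect to the C4a–C8a bond). A second electron transfer and loss of the ring proton rearomatize ring A and fix the O1–C8a bond, while protons are reduced to H2 at the cathode, so no chemical oxidant is needed. If the enol is oxidized first instead, the resulting 1,3-dicarbonyl radical can add through oxygen to the same carbon, so both manifolds converge on 7. Site selectivity rests on the fact that addition at a methoxy-bearing carbon cannot be completed by proton loss and stays reversible when no nucleophile is present to demethylate the adduct, which is why a fluorinated alcohol with a non-nucleophilic electrolyte is used and methanol and water are excluded. No stereocenter is formed, and the racemic center of 6 becomes sp2 C3. Overoxidation is limited by passing only slightly more than 2 F mol−1 and by the expectation that 7, whose O1 is tied up in a vinylogous ester, is somewhat harder to oxidize than 6.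

Step 5
Reactants: 7 5,6,7,8-tetramethoxy-2-(4-methoxyphenyl)-4-oxo-4H-chromen-3-yl acetate
Product: 8 3-hydroxy-5,6,7,8-tetramethoxy-2-(4-methoxyphenyl)-4H-chromen-4-one
Conditions: K2CO3 (1.2 equiv), degassed MeOH, 0 °C to rt, argon; then 1 M HCl
Reagents that add atoms: none
Why: Base-mediated transesterification of an enol acetate: methoxide attacks the acetyl carbonyl and releases the stabilized flavonolate, which is protonated on acidic work-up. The aryl methyl ethers and the pyranone ring are untouched at these temperatures, and air is excluded because flavonolates are oxygenated in base.

## Compound list

1 | 1,2,3,4-tetramethoxybenzene | COc1ccc(OC)c(OC)c1OC | starting material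
2 | acetic anhydride | CC(=O)OC(C)=O | starting material
3 | 1-(2,3,4,5-tetramethoxyphenyl)ethan-1-one | CC(=O)c1cc(OC)c(OC)c(OC)c1OC | intermediate
4 | methyl 4-methoxybenzoate | COC(=O)c1ccc(OC)cc1 | starting material
5 | 1-(4-methoxyphenyl)-3-(2,3,4,5-tetramethoxyphenyl)propane-1,3-dione | COc1ccc(C(=O)CC(=O)c2cc(OC)c(OC)c(OC)c2OC)cc1 | intermediate
6 | 1-(4-methoxyphenyl)-1,3-dioxo-3-(2,3,4,5-tetramethoxyphenyl)propan-2-yl acetate (racemic) | COc1ccc(C(=O)C(OC(C)=O)C(=O)c2cc(OC)c(OC)c(OC)c2OC)cc1 | intermediate
7 | 5,6,7,8-tetramethoxy-2-(4-methoxyphenyl)-4-oxo-4H-chromen-3-yl acetate | COc1ccc(-c2oc3c(OC)c(OC)c(OC)c(OC)c3c(=O)c2OC(C)=O)cc1 | intermediate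
8 | 3-hydroxy-5,6,7,8-tetramethoxy-2-(4-methoxyphenyl)-4H-chromen-4-one | COc1ccc(-c2oc3c(OC)c(OC)c(OC)c(OC)c3c(=O)c2O)cc1 | target

## Step count and least certain steps

Total steps: 5. Longest linear sequence: 5 steps (1 → 3 → 5 → 6 → 7 → 8); 2 and 4 enter as purchased building blocks.

**Step 4 (key step).** The most likely failure is quenching of the ring A radical cation at a methoxy-bearing carbon, followed by oxidative demethylation towards a quinone. The C5 and C8 oxygens are para to each other, and any adventitious nucleophile makes that path irreversible. Oxidation may also start at the enol and lead to coupling at the central carbon or to dimerization instead of O–C closure. The keto tautomer may not bring the oxygen within reach, so that material is consumed unproductively as more charge is passed.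

Fallback, by known chemistry, setting out from 3 and rejoining the route at 8. Ring bromination of 3 at its one free position with N-bromosuccinimide in MeCN should give 1-(2-bromo-3,4,5,6-tetramethoxyphenyl)ethan-1-one F1. Claisen condensation of F1 with 4 (NaH, THF, reflux) should give 1-(2-bromo-3,4,5,6-tetramethoxyphenyl)-3-(4-methoxyphenyl)propane-1,3-dione F2. Copper-catalysed intramolecular O-arylation (CuI, K2CO3, DMF, 110 °C) then closes the O1–C8a bond to give 5,6,7,8-tetramethoxy-2-(4-methoxyphenyl)chromen-4-one F3. The C3 oxygen is introduced by epoxidation of the C2=C3 bond with dimethyldioxirane in acetone, giving racemic 3,4,5,6-tetramethoxy-1a-(4-methoxyphenyl)-1a,7a-dihydro-7H-oxireno[2,3-b]chromen-7-one F4. Acid-catalysed opening of F4 (catalytic p-TsOH, CH2Cl2) with loss of the C3 proton gives 8 directly. This keeps the O1–C8a disconnection but pays for it with a halogen at C8a and a late C3 oxidation.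

**Step 3.** The iodine reagent may stop at a stable iodonium ylide of the diketone. Alternatively, the doubly activated carbon may suffer a second oxidation or C–C cleavage, because the product still carries an acidic hydrogen between two carbonyls.

Fallback, setting out from 5 and returning at 6. Chlorination of the central carbon with N-chlorosuccinimide (CH2Cl2, rt) should give racemic 2-chloro-1-(4-methoxyphenyl)-3-(2,3,4,5-tetramethoxyphenyl)propane-1,3-dione F5. Displacement of chloride with KOAc in DMF at rt returns to 6. This replaces the oxidative oxygen transfer by halogenation and nucleophilic substitution.

**Step 1.** Chelation-assisted cleavage of the methoxyl ortho to the new carbonyl may occur, or the conversion may stall because the chelating product ketone binds the catalyst.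

Fallback, setting out from 1 and returning at 3. Directed ortho-lithiation (nBuLi, TMEDA, THF, 0 °C) should give (2,3,4,5-tetramethoxyphenyl)lithium F6. This is acylated in the same flask with N-methoxy-N-methylacetamide (−78 °C to rt, then aq. NH4Cl) to give 3. The electrophilic substitution is thereby replaced by an anionic one that uses no Lewis acid.

## Further compounds

F1 | step 4 | 1-(2-bromo-3,4,5,6-tetramethoxyphenyl)ethan-1-one | CC(=O)c1c(Br)c(OC)c(OC)c(OC)c1OC
F2 | step 4 | 1-(2-bromo-3,4,5,6-tetramethoxyphenyl)-3-(4-methoxyphenyl)propane-1,3-dione | COc1ccc(C(=O)CC(=O)c2c(Br)c(OC)c(OC)c(OC)c2OC)cc1
F3 | step 4 | 5,6,7,8-tetramethoxy-2-(4-methoxyphenyl)chromen-4-one | COc1ccc(-c2cc(=O)c3c(OC)c(OC)c(OC)c(OC)c3o2)cc1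
F4 | step 4 | 3,4,5,6-tetramethoxy-1a-(4-methoxyphenyl)-1a,7a-dihydro-7H-oxireno[2,3-b]chromen-7-one (racemic, cis-fused epoxide) | COc1ccc(C23OC2C(=O)c2c(OC)c(OC)c(OC)c(OC)c2O3)cc1
F5 | step 3 | 2-chloro-1-(4-methoxyphenyl)-3-(2,3,4,5-tetramethoxyphenyl)propane-1,3-dione (racemic) | COc1ccc(C(=O)C(Cl)C(=O)c2cc(OC)c(OC)c(OC)c2OC)cc1
F6 | step 1 | (2,3,4,5-tetramethoxyphenyl)lithium | [Li]c1cc(OC)c(OC)c(OC)c1OC
A1 | alternative 1 | 3-(benzyloxy)-5,8-dihydroxy-6,7-dimethoxy-2-(4-methoxyphenyl)chromen-4-one | COc1ccc(-c2oc3c(O)c(OC)c(OC)c(O)c3c(=O)c2OCc2ccccc2)cc1
A2 | alternative 1 | 4-[5-(benzyloxy)-6-(4-methoxyphenyl)-4-oxo-4H-pyran-3-yl]-4-hydroxy-2,3-dimethoxycyclobut-2-en-1-one (racemic) | COc1ccc(-c2occ(C3(O)C(OC)=C(OC)C3=O)c(=O)c2OCc2ccccc2)cc1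
A3 | alternative 1 | dimethyl squarate (3,4-dimethoxycyclobut-3-ene-1,2-dione) | COC1=C(OC)C(=O)C1=O
A4 | alternative 2 | 3-bromo-5,6,7,8-tetramethoxy-2-(4-methoxyphenyl)chromen-4-one | COc1ccc(-c2oc3c(OC)c(OC)c(OC)c(OC)c3c(=O)c2Br)cc1
A5 | alternative 2 | tert-butyldimethyl{[4,5,6,7-tetramethoxy-2-(4-methoxyphenyl)benzofuran-3-yl]oxy}silane | COc1ccc(-c2oc3c(OC)c(OC)c(OC)c(OC)c3c2O[Si](C)(C)C(C)(C)C)cc1
A6 | alternative 2 | dibromocarbene | Br[C]Br
A7 | alternative 3 | 3-(benzyloxy)-2-(4-hydroxyphenyl)-5,6,7,8-tetramethoxychromen-4-one | COc1c(OC)c(OC)c2oc(-c3ccc(O)cc3)c(OCc3ccccc3)c(=O)c2c1OC
A8 | alternative 3 | 3-(benzyloxy)-2-ethynyl-5,6,7,8-tetramethoxychromen-4-one | C#Cc1oc2c(OC)c(OC)c(OC)c(OC)c2c(=O)c1OCc1ccccc1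
A9 | alternative 3 | (E)-1-methoxy-3-(trimethylsilyloxy)buta-1,3-diene | CO/C=C/C(=C)O[Si](C)(C)C
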